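The numbers in the tables were generated by integration from invented constants; scatter was added.

**The constants.** You asked for a quick number, and for that I need two constants. E falls at 0.0172 s⁻¹ in the dusk flask up to 25.0 s and at 0.0194 s⁻¹ in the noon flask up to 50.0 s, so I treat the loss as first order and take the mean, 0.0183 s⁻¹. The second constant is the split (the selectivity), the fraction of spent E found as G with Q counted in, read from the last dusk reading as 0.486.

| flask | E | remark | time |
|---|---|---|---|
| dusk | 0.21 M | the very flask that is asked about, followed so far |  |
| noon | 0.32 M | run made earlier |  |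
| flask | 0.21 M |  | 2.0 min |

- dusk (time / s: G / %, E / %): 10.0: 7, 86; 15.0: 16, 75; 25.0: 17, 65
- noon (time / s: G / %, E / %): 10.0: 6, 83; 20.0: 18, 74; 50.0: 29, 38

(readings scatter by 2 percentage points)

- in percentages every species weighs as the E in it: one J counts as two
- for G the Q are counted in
- as a solid, counted per litre of solution: Q
- the earlier runs were read with a standard deviation of 2 percentage points
- steps thought possible: E -> G; E -> Z; 2 E -> J; Q <-> G

* amount of G in percent of the E charged, at 25 s, 1.0 min and 2.0 min

**A noon test.** The noon flask had no part in that split. Applied to the E spent there, the split gives 30.1% G at 50.0 s, against 29% read, with readings scattered by 2 percentage points.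

**My reckoning.** For the dusk flask, the split times the E spent gives 17.8% G at 25 s, 32.4% at 1.0 min and 43.2% at 2.0 min.

**Your forecast.** It reads 18%, 33% and 44%, and it argues: “Because Q is included in G, Q ⇌ G does not change the total”. At 2.0 min mine is lower by 0.84 points.

**The result.** The dusk flask gives 18.0%, 32.8% and 44.1% G at the three times.

    E → G (k = 0.00890 s⁻¹)
    E → Z (k = 0.00890 s⁻¹)
    2 E → J (k = 1.70 × 10⁻⁵ M⁻¹ s⁻¹)
    Q ⇌ G, rate k4*(cs4 - [G]) while solid is left; crystals form when [G] > cs4 (solubility = 10.0 mM, k = 1.10 s⁻¹)

**The split.** The step from E to G and the step from E to Z use E at a ratio of 1.0 at the start and 1.0 at 2.0 min, and at that time the dusk flask holds G at 44.1%, level with Z at 44.1%. My split of 0.486, a reading from the dusk run, applied to the E spent by 2.0 min gives 42.8% G, and inside the G of the dusk flask 39.2% of the charge stands as Q.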